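I decided to reckon these flasks by the age of what is in them, in fractions of the charge, and to leave concentrations aside.

| flask | substrate | partner | remark | time |
|---|---|---|---|---|
| east | 0.050 M | 0.035 M | run made earlier |  |
| north-east | 0.050 M | 0.018 M | run made earlier |  |
| south | 0.050 M | 0.026 M | run made earlier |  |
| birch | 0.050 M (fed, over 9.60 min) | 0.0350 M | all but substrate at the start; substrate goes in evenly over 9.60 min, the run ends at 12 min | 12 min |
| maple | 0.050 M | 0.0350 M (fed, over 9.60 min) | all but partner at the start; partner goes in evenly over 9.60 min, the run ends at 12 min | 12 min |
| alder | 0.050 M | 0.0350 M | a single well-mixed tank run continuously and read at steady state, 12 min in it on average |  |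
| elm | 0.050 M | 0.0350 M | everything together in a closed stirred flask, run for 12 min | 12 min |

| run | time / min | target / % | substrate / % |
|---|---|---|---|
| east | 2.00 | 45 | 30 |
| east | 4.00 | 45 | 8 |
| east | 6.00 | 37 | 5 |
| east | 8.00 | 28 | 0 |
| east | 10.0 | 26 | 0 |
| east | 12.0 | 21 | 0 |
| north-east | 1.00 | 30 | 53 |
| north-east | 2.00 | 44 | 33 |
| north-east | 3.00 | 46 | 17 |
| north-east | 5.00 | 39 | 5 |
| north-east | 8.00 | 31 | 0 |
| north-east | 15.0 | 18 | 0 |
| south | 1.00 | 34 | 56 |
| south | 3.00 | 47 | 18 |
| south | 5.00 | 41 | 5 |
| south | 8.00 | 29 | 3 |
| south | 12.0 | 21 | 2 |
| south | 15.0 | 17 | 1 |

(each reading ± 1.5 percentage points)

- the stated concentrations are those of everything mixed, before any reaction; amounts are the same in each set-up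
- what may be going on: substrate -> target; substrate -> intermediate A; substrate -> intermediate B; partner + intermediate B -> side product; intermediate B <-> intermediate A; 2 partner -> homo dimer; target <-> isomer of the product
- the feed brings no volume worth counting
- the earlier runs were made in a closed, stirred flask

- the set-up with the highest amount of target at the outlet or at the end, in percent of the substrate put in ("none" if the first two lie within 2 percentage points) (birch / maple / alder / elm / none)
- amount of target at the outlet or at the end, in percent of the substrate put in, birch
- amount of target at the outlet or at the end, in percent of the substrate put in, maple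
- amount of target at the outlet or at the end, in percent of the substrate put in, alder
- amount of target at the outlet or at the end, in percent of the substrate put in, elm

The recipes give the same charges, so the flasks differ in when things enter. The readings came next. At 8.00 min the target stood at 28% in the east run and 31% in the north-east run, with about twice the partner in the east run, a gap of 3 percentage points against a scatter of 1.5 points. So I gave the partner no say over the target. In the north-east run the substrate went from 53% to 33% to 17% in equal steps of time, roughly a steady fraction each step, which is first-order behaviour. So I let each portion of substrate age by its own clock.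

Elm is the zero of the scale, since its whole charge is 12 min old at the end. But birch's portions spread evenly from 2.40 min to 12 min in age, symmetric about a mean age, the time since the middle of the feed, of 7.20 min. The east run, which has elm's recipe, fell from 37% at 6.00 min to 28% at 8.00 min. A straight line between those two readings gave me, as an estimate at that age, 31.6% for birch, against 21% read in the east run at 12.0 min, the age of elm's charge.

The forecast said “linear kinetics make this the batch curve averaged” and put birch first: birch 34%, maple 21.5%, alder 27.5%, elm 21.5%. Its birch figure is higher than my estimate.

The simulation gave birch 33.3%, maple 21.5%, alder 27.7%, elm 21.5%, with birch first.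

    substrate → target (k = 0.00762 s⁻¹)
    substrate → intermediate A (k = 0.00128 s⁻¹)
    substrate → intermediate B (k = 0.00101 s⁻¹)
    partner + intermediate B → side product (k = 0.0677 M⁻¹ s⁻¹)
    intermediate B ⇌ intermediate A (K = 0.440, k = 0.00117 s⁻¹)
    2 partner → homo dimer (k = 0.0904 M⁻¹ s⁻¹)
    target ⇌ isomer of the product (K = 3.82, k = 0.00320 s⁻¹)

Birch stood 1.7 points above my estimate at 7.20 min, which rests on two readings with a scatter of 1.5 points each. I then took birch again, read at 20 min instead. Its mean age becomes 15.2 min, and the readings nearest to that are 18% in the north-east run and 17% in the south run, both at 15.0 min. That birch flask held 19.1% target.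

The earlier runs and the new flask are simulated from invented constants, noise included.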